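**Retrosynthetic overview**

- Feature: the spiro carbon C-5 is quaternary, carries the C-1 methylene (CH2–O) of ring B, and sits in ring A between C-10 (C(CH3)OH) and C-6 (the CH with the 3-hydroxypropyl arm). With C-10 written as C=O this is a 2-(hydroxymethyl)cyclohexanone with a quaternary α-carbon, the retron of a semipinacol ring expansion.
- Key disconnection: the C-5–C-6 bond, by 1,2-shift of the allyl-bearing ring carbon in a 1-oxiranylcyclopentanol (BF3·OEt2). The epoxide comes from hydroxyl-directed epoxidation of the adduct of a trans-2-allyl-3-silylcyclopentanone (from cyclopentenone) with an alkenylcerium reagent made from (R)-benzyl glycidyl ether.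
- Ring order: cyclopentane (starting material) → ring A by ring expansion → ring B by Williamson closure O-2–C-1 → temporary eight-membered lactone (a tether that fixes the Z enal), opened at the end.
- Late stage: C-10 methyl by Grignard addition, arm by hydroboration, C-7 silyl group as latent ketone (Fleming–Tamao), triene by Wittig and Horner–Wadsworth–Emmons (HWE) olefinations, lactone reduction and allylic oxidation.

Key step: step 7

**Remarks on the chemistry**

- Locants: all spirocyclic compounds use the locants of the target's 2-oxaspiro[4.5]decane: C-1 (CH2O), O-2, C-3, C-4, C-5 (spiro), C-6 (CH with arm), C-7, C-8, C-9, C-10 (carbinol). TBS = tert-butyldimethylsilyl.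
- Design choice: the ring carbon next to the migrating CH carries SiMe2Ph (a latent hydroxyl) during the key step, not a silyloxy group. An oxygen there would withdraw electron density from the migrating carbon, and a 3-silyloxycyclopentanone is prone to β-elimination; the C–Si bond instead assists the shift and is oxidised later.
- The phosphonate-bearing carbon of the tether is a mixture of epimers; it is destroyed in the olefination.
- In step 1 the antipode of the chiral NHC ligand is chosen so that the (S)-C–Si centre is formed.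

**Route**

Step 1
Reactants: 1 cyclopent-2-en-1-one; 2 2-[dimethyl(phenyl)silyl]-4,4,5,5-tetramethyl-1,3,2-dioxaborolane; 3 allyl bromide
Product: 6 (2S,3S)-2-allyl-3-[dimethyl(phenyl)silyl]cyclopentan-1-one, via pinacolboron enolate 4 (not isolated), via lithium enolate 5 (not isolated)
Conditions: CuCl (2 mol %), chiral C1-symmetric imidazolinium tetrafluoroborate (NHC precursor, 2.2 mol %), NaOtBu (5 mol %), THF, −78 °C; MeLi (1.05 equiv), −78 °C; then 3, DMPU, −78 → −20 °C
Reagents that add atoms: methyllithium, [Li]C (supplies only the lithium of 5)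
Why: Enantioselective NHC–Cu-catalysed conjugate silyl transfer from the Si–B reagent sets the (S)-C–Si centre and leaves a regiodefined boron enolate which, after boron-to-lithium exchange, is allylated at C-2 anti to the bulky silyl group (conjugate addition–enolate alkylation), giving the trans ketone.

Step 2
Reactants: 7 (R)-benzyl glycidyl ether
Product: 8 (R)-1-(benzyloxy)pent-4-yn-2-ol
Conditions: LiC≡CH·H2NCH2CH2NH2, DMSO, 0 °C → rt; H2O
Reagents that add atoms: lithium acetylide ethylenediamine complex, [Li]C#C.NCCN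
Why: SN2 opening of the terminal epoxide at its CH2 by the acetylide leaves the stereocentre of the chiral-pool epoxide untouched.

Step 3
Reactants: 8 (R)-1-(benzyloxy)pent-4-yn-2-ol
Product: 9 (R)-{[1-(benzyloxy)pent-4-yn-2-yl]oxy}(tert-butyl)dimethylsilane
Conditions: TBSCl, imidazole, DMF, rt
Reagents that add atoms: tert-butyldimethylsilyl chloride, CC(C)(C)[Si](C)(C)Cl
Why: Silyl ether protection of the secondary alcohol masks the future ring-B oxygen through the organolithium and Lewis acid steps.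

Step 4
Reactants: 9 (R)-{[1-(benzyloxy)pent-4-yn-2-yl]oxy}(tert-butyl)dimethylsilane
Product: 11 (R)-{[1-(benzyloxy)-4-bromopent-4-en-2-yl]oxy}(tert-butyl)dimethylsilane, via (Z)-2-bromoalkenyl-9-BBN 10 (not isolated)
Conditions: B-bromo-9-BBN, CH2Cl2, 0 °C; then AcOH, 0 °C → rt
Reagents that add atoms: B-bromo-9-borabicyclo[3.3.1]nonane, BrB1C2CCCC1CCC2
Why: Syn-bromoboration of the terminal alkyne places bromine on the internal carbon, and protonolysis of the alkenyl C–B bond with acetic acid leaves the 2-bromo-1-alkene (haloboration–protodeboronation).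

Step 5
Reactants: 11 (R)-{[1-(benzyloxy)-4-bromopent-4-en-2-yl]oxy}(tert-butyl)dimethylsilane; 6 (2S,3S)-2-allyl-3-[dimethyl(phenyl)silyl]cyclopentan-1-one
Product: 14 (1S,2S,3S)-2-allyl-1-[(4R)-5-(benzyloxy)-4-(TBSO)pent-1-en-2-yl]-3-[dimethyl(phenyl)silyl]cyclopentan-1-ol, via alkenyllithium 12 (not isolated), via alkenylcerium dichloride 13 (not isolated)
Conditions: t-BuLi (2.05 equiv), Et2O, −78 °C; anhydrous CeCl3, THF, −78 °C; then 6, −78 → −40 °C; H2O
Reagents that add atoms: tert-butyllithium, [Li]C(C)(C)C (supplies only the lithium of 12); cerium trichloride, Cl[Ce](Cl)Cl (supplies only the CeCl2 of 13)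
Why: Bromine–lithium exchange and transmetalation to the weakly basic organocerium reagent allow 1,2-addition to the enolisable cyclopentanone, with attack anti to the adjacent allyl group so that the new (1S) carbinol has OH cis to allyl.

Step 6
Reactants: 14 (1S,2S,3S)-2-allyl-1-[(4R)-5-(benzyloxy)-4-(TBSO)pent-1-en-2-yl]-3-[dimethyl(phenyl)silyl]cyclopentan-1-ol
Product: 15 (1S,2S,3S)-2-allyl-1-{(2R)-2-[(2R)-3-(benzyloxy)-2-(TBSO)propyl]oxiran-2-yl}-3-[dimethyl(phenyl)silyl]cyclopentan-1-ol
Conditions: VO(acac)2 (5 mol %), t-BuOOH (1.5 equiv, decane), CH2Cl2, 0 °C → rt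
Reagents that add atoms: tert-butyl hydroperoxide, CC(C)(C)OO
Why: Hydroxyl-directed vanadium-catalysed epoxidation is selective for the allylic alkene over the remote allyl group, and the vanadate transition state (O–C–C=C near 45°) places the less substituted ring CH2 next to the alkene substituent and the allyl-bearing ring carbon away from it, which should deliver oxygen to the face giving the (R)-epoxide.

Step 7
Reactants: 15 (1S,2S,3S)-2-allyl-1-{(2R)-2-[(2R)-3-(benzyloxy)-2-(TBSO)propyl]oxiran-2-yl}-3-[dimethyl(phenyl)silyl]cyclopentan-1-ol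
Product: 16 (2S,3S,4S)-3-allyl-2-[(2R)-3-(benzyloxy)-2-(TBSO)propyl]-4-[dimethyl(phenyl)silyl]-2-(hydroxymethyl)cyclohexan-1-one
Conditions: BF3·OEt2 (1.1 equiv), CH2Cl2, −78 °C; H2O quench at −78 °C
Reagents that add atoms: none
Why: BF3 binds the epoxide oxygen and weakens the C–O bond at the tertiary epoxide carbon while the antiperiplanar cyclopentane bond C-1–C-2 (C-2 is the allyl-bearing CH) shifts to that carbon in concert and the carbinol becomes the ketone, a Lewis acid semipinacol rearrangement of a 2,3-epoxy alcohol whose closest known reaction type is the ring expansion of 1-oxiranylcycloalkanols to 2-(hydroxymethyl)cycloalkanones. Ring A is closed not by a cyclisation but by this suprafacial 1,2-alkyl shift, which enlarges the cyclopentane by one carbon and forms the C-5–C-6 bond of the target. The new quaternary stereocentre arises by inversion at the epoxide carbon (backside entry of the migrating bond), so the (R)-epoxide from step 6 gives the (2S) ketone, while the migrating CH keeps its configuration. The selectivity needed is migration of the allyl-bearing CH and not of the ring CH2; it is secured by the higher substitution of that carbon and by the C–Si bond on its neighbour, which lies nearly anti to the migrating bond in the pseudo-equatorial conformer and stabilises positive charge on the migrating carbon (β-silicon effect, as in silicon-directed Baeyer–Villiger and Wagner–Meerwein shifts). A concerted shift at −78 °C in CH2Cl2 is expected to outrun ionisation to a free cation and capture by the benzyl ether oxygen, and the silyl ether, the C–Si bond and the allyl group should tolerate the conditions.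

Step 8
Reactants: 16 (2S,3S,4S)-3-allyl-2-[(2R)-3-(benzyloxy)-2-(TBSO)propyl]-4-[dimethyl(phenyl)silyl]-2-(hydroxymethyl)cyclohexan-1-one
Product: 17 {(1S,2S,3S)-2-allyl-1-[(2R)-3-(benzyloxy)-2-(TBSO)propyl]-3-[dimethyl(phenyl)silyl]-6-oxocyclohexyl}methyl 4-methylbenzenesulfonate
Conditions: TsCl, pyridine, DMAP (cat.), CH2Cl2, 0 °C → rt
Reagents that add atoms: p-toluenesulfonyl chloride, Cc1ccc(cc1)S(Cl)(=O)=O
Why: Sulfonylation of the only free hydroxyl, a primary neopentyl alcohol, makes C-1 the electrophile for ring B, and the quaternary α-carbon rules out β-elimination.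

Step 9
Reactants: 17 {(1S,2S,3S)-2-allyl-1-[(2R)-3-(benzyloxy)-2-(TBSO)propyl]-3-[dimethyl(phenyl)silyl]-6-oxocyclohexyl}methyl 4-methylbenzenesulfonate
Product: 19 (3R,5S,6S,7S)-6-allyl-3-[(benzyloxy)methyl]-7-[dimethyl(phenyl)silyl]-2-oxaspiro[4.5]decan-10-one, via hydroxy tosylate 18 (not isolated)
Conditions: TBAF (1.2 equiv), THF, 0 → 50 °C
Reagents that add atoms: none
Why: Fluoride removes the TBS group and the liberated C-3 alkoxide closes ring B by 5-exo-tet Williamson displacement of the tosylate, the C-3 stereocentre being the nucleophile and therefore retained, with the gem-disubstituted C-5 favouring closure over hemiketal-mediated fragmentation.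

Step 10
Reactants: 19 (3R,5S,6S,7S)-6-allyl-3-[(benzyloxy)methyl]-7-[dimethyl(phenyl)silyl]-2-oxaspiro[4.5]decan-10-one
Product: 20 (3R,5S,6S,7S,10S)-6-allyl-3-[(benzyloxy)methyl]-7-[dimethyl(phenyl)silyl]-10-methyl-2-oxaspiro[4.5]decan-10-ol
Conditions: MeMgBr (3 equiv), THF, −78 → 0 °C; H2O
Reagents that add atoms: methylmagnesium bromide, C[Mg]Br
Why: Grignard 1,2-addition should occur axially, anti to the axial C-1 methylene of ring B in the chair that keeps the allyl and silyl groups equatorial, which gives the (10S) carbinol with OH cis to C-1 and to the C-6 substituent.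

Step 11
Reactants: 20 (3R,5S,6S,7S,10S)-6-allyl-3-[(benzyloxy)methyl]-7-[dimethyl(phenyl)silyl]-10-methyl-2-oxaspiro[4.5]decan-10-ol
Product: 22 (3R,5S,6S,7S,10S)-3-[(benzyloxy)methyl]-7-[dimethyl(phenyl)silyl]-6-(3-hydroxypropyl)-10-methyl-2-oxaspiro[4.5]decan-10-ol, via B-alkyl-9-BBN 21 (not isolated)
Conditions: 9-BBN (3 equiv), THF, 0 °C → rt; NaOH, H2O2, 0 °C → rt
Reagents that add atoms: 9-borabicyclo[3.3.1]nonane, B1C2CCCC1CCC2 (supplies only the boron framework of 21); hydrogen peroxide, OO
Why: 9-BBN hydroborates the only alkene, the terminal allyl group, in the anti-Markovnikov sense and oxidation of the C–B bond gives the primary alcohol (hydroboration–oxidation), the C–Si bond being inert to alkaline peroxide.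

Step 12
Reactants: 22 (3R,5S,6S,7S,10S)-3-[(benzyloxy)methyl]-7-[dimethyl(phenyl)silyl]-6-(3-hydroxypropyl)-10-methyl-2-oxaspiro[4.5]decan-10-ol; 23 2-(diethoxyphosphoryl)propanoic acid
Product: 24 3-{(3R,5S,6S,7S,10S)-3-[(benzyloxy)methyl]-7-[dimethyl(phenyl)silyl]-10-hydroxy-10-methyl-2-oxaspiro[4.5]decan-6-yl}propyl 2-(diethoxyphosphoryl)propanoate
Conditions: DCC, DMAP (cat.), CH2Cl2, 0 °C → rt
Reagents that add atoms: none
Why: Carbodiimide (Steglich) esterification acylates only the primary alcohol, the tertiary carbinol being too hindered, and installs the phosphonate tether on the C-6 arm.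

Step 13
Reactants: 24 3-{(3R,5S,6S,7S,10S)-3-[(benzyloxy)methyl]-7-[dimethyl(phenyl)silyl]-10-hydroxy-10-methyl-2-oxaspiro[4.5]decan-6-yl}propyl 2-(diethoxyphosphoryl)propanoate
Product: 25 3-{(3R,5S,6S,7S,10S)-3-[(benzyloxy)methyl]-7,10-dihydroxy-10-methyl-2-oxaspiro[4.5]decan-6-yl}propyl 2-(diethoxyphosphoryl)propanoate
Conditions: KBr, NaOAc, AcOOH (32 % in AcOH), AcOH, 0 °C → rt
Reagents that add atoms: peracetic acid, CC(=O)OO
Why: Fleming–Tamao oxidation (bromodesilylation of the phenyl group, then peracid-induced 1,2-shift from silicon to oxygen) converts C–Si into C–OH with retention, and no alkene or ketone is present at this stage to interfere.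

Step 14
Reactants: 25 3-{(3R,5S,6S,7S,10S)-3-[(benzyloxy)methyl]-7,10-dihydroxy-10-methyl-2-oxaspiro[4.5]decan-6-yl}propyl 2-(diethoxyphosphoryl)propanoate
Product: 26 3-{(3R,5S,6S,10S)-3-[(benzyloxy)methyl]-10-hydroxy-10-methyl-7-oxo-2-oxaspiro[4.5]decan-6-yl}propyl 2-(diethoxyphosphoryl)propanoate
Conditions: Dess–Martin periodinane, CH2Cl2, rt
Reagents that add atoms: none
Why: Dess–Martin oxidation converts the secondary alcohol into the C-7 ketone and leaves the tertiary alcohol and the phosphonate untouched.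

Step 15
Reactants: 26 3-{(3R,5S,6S,10S)-3-[(benzyloxy)methyl]-10-hydroxy-10-methyl-7-oxo-2-oxaspiro[4.5]decan-6-yl}propyl 2-(diethoxyphosphoryl)propanoate
Product: 27 (3R,5S,6R,10S)-3-[(benzyloxy)methyl]-10-hydroxy-10-methyl-2-oxaspiro[4.5]decane carrying an eight-membered (Z)-α-methyl-α,β-unsaturated lactone fused at C-6/C-7 (C-6–CH2CH2CH2–O–C(=O)–C(CH3)=C-7)
Conditions: NaH (3 equiv), THF (0.002 M, slow addition of 26), 0 → 60 °C
Reagents that add atoms: none
Why: Proposed new method: the phosphonate carbanion held on the C-6 arm can reach only the adjacent C-7 ketone, so aldol-type addition and syn-elimination of phosphate (intramolecular Horner–Wadsworth–Emmons reaction) should close an eight-membered lactone whose ring forces the ester carbon cis to C-6, which is the required Z tetrasubstituted alkene; the closest known reaction types are the intermolecular HWE olefination of cyclohexanones with 2-phosphonopropanoates and HWE macrolactonisation, but closure of an eight-membered lactone onto a hindered ketone has not been shown.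

Step 16
Reactants: 27 the (3R,5S,6R,10S) benzyl ether lactone
Product: 28 (3R,5S,6R,10S)-3-(hydroxymethyl) lactone (27 without the benzyl group)
Conditions: H2 (1 atm), Pd/C (10 %), EtOAc, rt
Reagents that add atoms: none
Why: Hydrogenolysis cleaves the benzyl ether, while the tetrasubstituted conjugated ring alkene is too hindered to be hydrogenated at 1 atm.

Step 17
Reactants: 28 (3R,5S,6R,10S)-3-(hydroxymethyl) lactone
Product: 29 (3R,5S,6R,10S)-3-formyl lactone (2-oxaspiro[4.5]decane-3-carbaldehyde)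
Conditions: Dess–Martin periodinane, CH2Cl2, 0 °C → rt
Reagents that add atoms: none
Why: Dess–Martin oxidation of the primary alcohol under non-basic conditions gives the α-alkoxy aldehyde without epimerisation at C-3, the tertiary alcohol being inert.

Step 18
Reactants: 29 (3R,5S,6R,10S)-3-formyl lactone; 30 2-(triphenyl-λ5-phosphanylidene)propanal
Product: 31 (3R,5S,6R,10S)-3-[(1E)-2-methyl-3-oxoprop-1-enyl] lactone
Conditions: toluene, 80 °C
Reagents that add atoms: none
Why: Wittig reaction with the stabilised formyl ylide should give the (E)-2-methyl enal under neutral conditions that neither epimerise C-3 nor touch the lactone.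

Step 19
Reactants: 32 geranyl bromide; 33 triethyl phosphite
Product: 34 diethyl [(2E)-3,7-dimethylocta-2,6-dienyl]phosphonate
Conditions: neat, 130 °C, EtBr distilled off
Reagents that add atoms: none
Why: Michaelis–Arbuzov reaction of the primary allylic bromide (SN2 at C-1, then dealkylation of the phosphonium salt) gives the allylic phosphonate with the (E) alkene preserved.

Step 20
Reactants: 31 (3R,5S,6R,10S)-3-[(1E)-2-methyl-3-oxoprop-1-enyl] lactone; 34 diethyl [(2E)-3,7-dimethylocta-2,6-dienyl]phosphonate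
Product: 36 (3R,5S,6R,10S)-3-[(1E,3E,5E)-2,6,10-trimethylundeca-1,3,5,9-tetraenyl] lactone, via lithiated phosphonate 35 (not isolated)
Conditions: 34, n-BuLi, THF, −78 °C; then 31 (0.4 equiv relative to 35), −78 → −20 °C
Reagents that add atoms: n-butyllithium, [Li]CCCC (supplies only the lithium of 35)
Why: HWE olefination in which the lithiated allylic phosphonate reacts at its α-carbon with the enal should form the new disubstituted alkene with E selectivity and complete the all-E triene, the aldehyde reacting far faster than the lactone at low temperature.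

Step 21
Reactants: 36 (3R,5S,6R,10S) triene lactone
Product: 37 (3R,5S,6R,10S)-7-[(2Z)-1-hydroxypropan-2-ylidene]-6-(3-hydroxypropyl)-10-methyl-3-[(1E,3E,5E)-2,6,10-trimethylundeca-1,3,5,9-tetraenyl]-2-oxaspiro[4.5]decan-10-ol
Conditions: i-Bu2AlH (5 equiv), CH2Cl2, −78 → 0 °C; aq. potassium sodium tartrate
Reagents that add atoms: none
Why: i-Bu2AlH reduces the lactone fully to the primary allylic alcohol and the 3-hydroxypropyl arm without touching the triene, so the alkene geometry fixed in the ring is carried into the open chain.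

Step 22
Reactants: 37 the triol
Product: 38 CNP0220216.1, (2Z)-2-{(3R,5S,6R,10S)-10-hydroxy-6-(3-hydroxypropyl)-10-methyl-3-[(1E,3E,5E)-2,6,10-trimethylundeca-1,3,5,9-tetraenyl]-2-oxaspiro[4.5]decan-7-ylidene}propanal
Conditions: activated MnO2 (20 equiv), CH2Cl2, rt
Reagents that add atoms: none
Why: MnO2 oxidises only the allylic primary alcohol to the Z enal and leaves the saturated primary alcohol, the tertiary alcohol and the triene intact (chemoselective allylic oxidation).

**Compound list**

1 | cyclopent-2-en-1-one | O=C1C=CCC1 | starting material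
2 | 2-[dimethyl(phenyl)silyl]-4,4,5,5-tetramethyl-1,3,2-dioxaborolane | CC1(C)OB(OC1(C)C)[Si](C)(C)c1ccccc1 | starting material
3 | allyl bromide | C=CCBr | starting material
4 | (S)-2-({3-[dimethyl(phenyl)silyl]cyclopent-1-en-1-yl}oxy)-4,4,5,5-tetramethyl-1,3,2-dioxaborolane (not isolated) | CC1(C)OB(OC2=C[C@@H]([Si](C)(C)c3ccccc3)CC2)OC1(C)C | intermediate
5 | lithium (S)-3-[dimethyl(phenyl)silyl]cyclopent-1-en-1-olate (not isolated) | [Li]OC1=C[C@@H]([Si](C)(C)c2ccccc2)CC1 | intermediate
6 | (2S,3S)-2-allyl-3-[dimethyl(phenyl)silyl]cyclopentan-1-one | O=C1CC[C@H]([Si](C)(C)c2ccccc2)[C@H]1CC=C | intermediate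
7 | (R)-benzyl glycidyl ether | C(c1ccccc1)OC[C@H]1CO1 | starting material
8 | (R)-1-(benzyloxy)pent-4-yn-2-ol | C(c1ccccc1)OC[C@H](O)CC#C | intermediate
9 | (R)-{[1-(benzyloxy)pent-4-yn-2-yl]oxy}(tert-butyl)dimethylsilane | C(c1ccccc1)OC[C@H](O[Si](C)(C)C(C)(C)C)CC#C | intermediate
10 | 9-[(1Z,4R)-5-(benzyloxy)-2-bromo-4-(TBSO)pent-1-enyl]-9-borabicyclo[3.3.1]nonane (not isolated) | C(c1ccccc1)OC[C@H](O[Si](C)(C)C(C)(C)C)C/C(Br)=C/B1C2CCCC1CCC2 | intermediate
11 | (R)-{[1-(benzyloxy)-4-bromopent-4-en-2-yl]oxy}(tert-butyl)dimethylsilane | C(c1ccccc1)OC[C@H](O[Si](C)(C)C(C)(C)C)CC(Br)=C | intermediate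
12 | [(4R)-5-(benzyloxy)-4-(TBSO)pent-1-en-2-yl]lithium (not isolated) | C(c1ccccc1)OC[C@H](O[Si](C)(C)C(C)(C)C)CC([Li])=C | intermediate
13 | [(4R)-5-(benzyloxy)-4-(TBSO)pent-1-en-2-yl]cerium dichloride (not isolated) | C(c1ccccc1)OC[C@H](O[Si](C)(C)C(C)(C)C)CC(=C)[Ce](Cl)Cl | intermediate
14 | (1S,2S,3S)-2-allyl-1-[(4R)-5-(benzyloxy)-4-(TBSO)pent-1-en-2-yl]-3-[dimethyl(phenyl)silyl]cyclopentan-1-ol | C(c1ccccc1)OC[C@H](O[Si](C)(C)C(C)(C)C)CC(=C)[C@]1(O)CC[C@H]([Si](C)(C)c2ccccc2)[C@H]1CC=C | intermediate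
15 | (1S,2S,3S)-2-allyl-1-{(2R)-2-[(2R)-3-(benzyloxy)-2-(TBSO)propyl]oxiran-2-yl}-3-[dimethyl(phenyl)silyl]cyclopentan-1-ol | C(c1ccccc1)OC[C@H](O[Si](C)(C)C(C)(C)C)C[C@@]2(CO2)[C@]3(O)CC[C@H]([Si](C)(C)c4ccccc4)[C@H]3CC=C | intermediate
16 | (2S,3S,4S)-3-allyl-2-[(2R)-3-(benzyloxy)-2-(TBSO)propyl]-4-[dimethyl(phenyl)silyl]-2-(hydroxymethyl)cyclohexan-1-one | C(c1ccccc1)OC[C@H](O[Si](C)(C)C(C)(C)C)C[C@@]2(CO)[C@H](CC=C)[C@@H]([Si](C)(C)c3ccccc3)CCC2=O | intermediate
17 | {(1S,2S,3S)-2-allyl-1-[(2R)-3-(benzyloxy)-2-(TBSO)propyl]-3-[dimethyl(phenyl)silyl]-6-oxocyclohexyl}methyl 4-methylbenzenesulfonate | C(c1ccccc1)OC[C@H](O[Si](C)(C)C(C)(C)C)C[C@@]2(COS(=O)(=O)c3ccc(C)cc3)[C@H](CC=C)[C@@H]([Si](C)(C)c4ccccc4)CCC2=O | intermediate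
18 | {(1S,2S,3S)-2-allyl-1-[(2R)-3-(benzyloxy)-2-hydroxypropyl]-3-[dimethyl(phenyl)silyl]-6-oxocyclohexyl}methyl 4-methylbenzenesulfonate (not isolated) | C(c1ccccc1)OC[C@H](O)C[C@@]2(COS(=O)(=O)c3ccc(C)cc3)[C@H](CC=C)[C@@H]([Si](C)(C)c4ccccc4)CCC2=O | intermediate
19 | (3R,5S,6S,7S)-6-allyl-3-[(benzyloxy)methyl]-7-[dimethyl(phenyl)silyl]-2-oxaspiro[4.5]decan-10-one | C(c1ccccc1)OC[C@H]1C[C@@]2(CO1)[C@H](CC=C)[C@@H]([Si](C)(C)c3ccccc3)CCC2=O | intermediate
20 | (3R,5S,6S,7S,10S)-6-allyl-3-[(benzyloxy)methyl]-7-[dimethyl(phenyl)silyl]-10-methyl-2-oxaspiro[4.5]decan-10-ol | C(c1ccccc1)OC[C@H]1C[C@@]2(CO1)[C@H](CC=C)[C@@H]([Si](C)(C)c3ccccc3)CC[C@]2(C)O | intermediate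
21 | B-alkyl-9-BBN adduct of 20 at the terminal allyl carbon (not isolated) | C(c1ccccc1)OC[C@H]1C[C@@]2(CO1)[C@H](CCCB3C4CCCC3CCC4)[C@@H]([Si](C)(C)c5ccccc5)CC[C@]2(C)O | intermediate
22 | (3R,5S,6S,7S,10S)-3-[(benzyloxy)methyl]-7-[dimethyl(phenyl)silyl]-6-(3-hydroxypropyl)-10-methyl-2-oxaspiro[4.5]decan-10-ol | C(c1ccccc1)OC[C@H]1C[C@@]2(CO1)[C@H](CCCO)[C@@H]([Si](C)(C)c3ccccc3)CC[C@]2(C)O | intermediate
23 | 2-(diethoxyphosphoryl)propanoic acid | CC(C(=O)O)P(=O)(OCC)OCC | starting material
24 | 3-{(3R,5S,6S,7S,10S)-3-[(benzyloxy)methyl]-7-[dimethyl(phenyl)silyl]-10-hydroxy-10-methyl-2-oxaspiro[4.5]decan-6-yl}propyl 2-(diethoxyphosphoryl)propanoate | C(c1ccccc1)OC[C@H]1C[C@@]2(CO1)[C@H](CCCOC(=O)C(C)P(=O)(OCC)OCC)[C@@H]([Si](C)(C)c3ccccc3)CC[C@]2(C)O | intermediate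
25 | 3-{(3R,5S,6S,7S,10S)-3-[(benzyloxy)methyl]-7,10-dihydroxy-10-methyl-2-oxaspiro[4.5]decan-6-yl}propyl 2-(diethoxyphosphoryl)propanoate | C(c1ccccc1)OC[C@H]1C[C@@]2(CO1)[C@H](CCCOC(=O)C(C)P(=O)(OCC)OCC)[C@@H](O)CC[C@]2(C)O | intermediate
26 | 3-{(3R,5S,6S,10S)-3-[(benzyloxy)methyl]-10-hydroxy-10-methyl-7-oxo-2-oxaspiro[4.5]decan-6-yl}propyl 2-(diethoxyphosphoryl)propanoate | C(c1ccccc1)OC[C@H]1C[C@@]2(CO1)[C@H](CCCOC(=O)C(C)P(=O)(OCC)OCC)C(=O)CC[C@]2(C)O | intermediate
27 | (3R,5S,6R,10S) benzyl ether of the tricyclic eight-membered (Z)-lactone | C(c1ccccc1)OC[C@H]1C[C@@]2(CO1)[C@@H]3CCCOC(=O)/C(C)=C3/CC[C@]2(C)O | intermediate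
28 | (3R,5S,6R,10S)-3-(hydroxymethyl) tricyclic (Z)-lactone | OC[C@H]1C[C@@]2(CO1)[C@@H]3CCCOC(=O)/C(C)=C3/CC[C@]2(C)O | intermediate
29 | (3R,5S,6R,10S)-3-formyl tricyclic (Z)-lactone | O=C[C@H]1C[C@@]2(CO1)[C@@H]3CCCOC(=O)/C(C)=C3/CC[C@]2(C)O | intermediate
30 | 2-(triphenyl-λ5-phosphanylidene)propanal | CC(C=O)=P(c1ccccc1)(c1ccccc1)c1ccccc1 | starting material
31 | (3R,5S,6R,10S)-3-[(1E)-2-methyl-3-oxoprop-1-enyl] tricyclic (Z)-lactone | O=C/C(C)=C/[C@H]1C[C@@]2(CO1)[C@@H]3CCCOC(=O)/C(C)=C3/CC[C@]2(C)O | intermediate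
32 | geranyl bromide | CC(C)=CCC/C(C)=C/CBr | starting material
33 | triethyl phosphite | CCOP(OCC)OCC | starting material
34 | diethyl [(2E)-3,7-dimethylocta-2,6-dienyl]phosphonate | CC(C)=CCC/C(C)=C/CP(=O)(OCC)OCC | intermediate
35 | α-lithiated diethyl geranylphosphonate (not isolated) | CC(C)=CCC/C(C)=C/C([Li])P(=O)(OCC)OCC | intermediate
36 | (3R,5S,6R,10S)-3-[(1E,3E,5E)-2,6,10-trimethylundeca-1,3,5,9-tetraenyl] tricyclic (Z)-lactone | CC(C)=CCC/C(C)=C/C=C/C(C)=C/[C@H]1C[C@@]2(CO1)[C@@H]3CCCOC(=O)/C(C)=C3/CC[C@]2(C)O | intermediate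
37 | (3R,5S,6R,10S)-7-[(2Z)-1-hydroxypropan-2-ylidene]-6-(3-hydroxypropyl)-10-methyl-3-[(1E,3E,5E)-2,6,10-trimethylundeca-1,3,5,9-tetraenyl]-2-oxaspiro[4.5]decan-10-ol | CC(C)=CCC/C(C)=C/C=C/C(C)=C/[C@H]1C[C@@]2(CO1)[C@H](CCCO)/C(=C(/C)CO)CC[C@]2(C)O | intermediate
38 | CNP0220216.1 | CC(C)=CCC/C(C)=C/C=C/C(C)=C/[C@H]1C[C@@]2(CO1)[C@H](CCCO)/C(=C(/C)C=O)CC[C@]2(C)O | target

**Step count**

Total: 22 steps. Longest linear sequence: 20 steps (from 7 through steps 2–18 and 20–22).

**Steps most likely to fail**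

1. Step 15 (proposed new method). Closure of the eight-membered ring may be outpaced by intermolecular olefination and oligomerisation, or by enolisation of the hindered C-7 ketone, so that no lactone forms. The fallback uses known aldol-type ring closure followed by E1cB elimination; it sets out from 22 and returns at 27. Alcohol 22 is acylated with 2-bromopropanoyl bromide and pyridine to the 2-bromopropanoate F1. Fleming–Tamao oxidation as in step 13 gives the C-7 alcohol F2, and Dess–Martin oxidation gives the keto bromo ester F3. SmI2 in THF at high dilution effects an intramolecular Reformatsky reaction (known for medium-ring lactones), and the samarium aldolate is trapped with Ac2O as the β-acetoxy lactone F4. DBU then eliminates acetate across the only acidic α-position; the ring again forces the Z alkene, giving 27.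

2. Step 7 (key step). The BF3-complexed epoxide may ionise to an open tertiary cation (elimination, loss of stereospecificity), be captured by the benzyl ether oxygen, or suffer competing migration of the ring CH2. The fallback triggers the same ring expansion without a Lewis acid or an epoxide; it sets out from 14 and returns at 19. Allylic alcohol 14 is treated with NBS in CH2Cl2/i-PrOH at −20 °C (known halonium-induced semipinacol ring expansion of 1-alkenylcycloalkanols), giving the β-bromo ketone F5. The bridged bromonium ion keeps the shift anti, and C-5 epimers, if formed, would be separated at this stage. TBAF then removes the TBS group and the alkoxide displaces bromide to give 19 directly.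

3. Step 1. Incomplete boron-to-lithium exchange or proton transfer between enolate and product may lead to unallylated ketone, over-allylation or loss of regiocontrol. The fallback separates the two events and fixes the regiochemistry with a classical blocking group; it sets out from 1 and returns at 6. The same CuCl/NHC-catalysed silyl transfer, quenched with water, gives (S)-3-[dimethyl(phenyl)silyl]cyclopentan-1-one F6. Formylation (HCO2Et, NaH) at the less hindered C-5 gives the hydroxymethylene ketone F7, and n-BuSH/TsOH converts it into the n-butylthiomethylene ketone F8. Deprotonation (KOtBu) can now occur only at C-2, and allyl bromide enters anti to silicon to give F9. Hot aqueous KOH in diethylene glycol removes the blocking group and gives 6.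

**Further compounds**

F1 | step 15 | 3-{(3R,5S,6S,7S,10S)-3-[(benzyloxy)methyl]-7-[dimethyl(phenyl)silyl]-10-hydroxy-10-methyl-2-oxaspiro[4.5]decan-6-yl}propyl 2-bromopropanoate | C(c1ccccc1)OC[C@H]1C[C@@]2(CO1)[C@H](CCCOC(=O)C(C)Br)[C@@H]([Si](C)(C)c3ccccc3)CC[C@]2(C)O
F2 | step 15 | 3-{(3R,5S,6S,7S,10S)-3-[(benzyloxy)methyl]-7,10-dihydroxy-10-methyl-2-oxaspiro[4.5]decan-6-yl}propyl 2-bromopropanoate | C(c1ccccc1)OC[C@H]1C[C@@]2(CO1)[C@H](CCCOC(=O)C(C)Br)[C@@H](O)CC[C@]2(C)O
F3 | step 15 | 3-{(3R,5S,6S,10S)-3-[(benzyloxy)methyl]-10-hydroxy-10-methyl-7-oxo-2-oxaspiro[4.5]decan-6-yl}propyl 2-bromopropanoate | C(c1ccccc1)OC[C@H]1C[C@@]2(CO1)[C@H](CCCOC(=O)C(C)Br)C(=O)CC[C@]2(C)O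
F4 | step 15 | C-7 acetoxy eight-membered saturated lactone (β-acetoxy precursor of 27) | C(c1ccccc1)OC[C@H]1C[C@@]2(CO1)[C@@H]3CCCOC(=O)C(C)C3(OC(C)=O)CC[C@]2(C)O
F5 | step 7 | (2R,3S,4S)-3-allyl-2-[(2R)-3-(benzyloxy)-2-(TBSO)propyl]-2-(bromomethyl)-4-[dimethyl(phenyl)silyl]cyclohexan-1-one | C(c1ccccc1)OC[C@H](O[Si](C)(C)C(C)(C)C)C[C@@]2(CBr)[C@H](CC=C)[C@@H]([Si](C)(C)c3ccccc3)CCC2=O
F6 | step 1 | (S)-3-[dimethyl(phenyl)silyl]cyclopentan-1-one | O=C1CC[C@H]([Si](C)(C)c2ccccc2)C1
F7 | step 1 | (S)-3-[dimethyl(phenyl)silyl]-5-(hydroxymethylene)cyclopentan-1-one | O=C1C(=CO)C[C@H]([Si](C)(C)c2ccccc2)C1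
F8 | step 1 | (S)-5-[(butylsulfanyl)methylene]-3-[dimethyl(phenyl)silyl]cyclopentan-1-one | O=C1C(=CSCCCC)C[C@H]([Si](C)(C)c2ccccc2)C1
F9 | step 1 | (2S,3S)-2-allyl-5-[(butylsulfanyl)methylene]-3-[dimethyl(phenyl)silyl]cyclopentan-1-one | O=C1C(=CSCCCC)C[C@H]([Si](C)(C)c2ccccc2)[C@H]1CC=C
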